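**Plan**
- Retrosynthesis: the C–Cl bond and then the chlorinated five-membered ring are removed first (the ring by reversing a 1,2-acyl shift onto a C11≡C1′ alkyne, back to an alkyne and a four-carbon cyclobutenedione), then the C8–CH3 bond, and last the decalin bonds C5–C10 and C8–C9 are cut together in a retro-[4+2].
- Forward: an acyclic chain is joined at C3–C4 (cuprate addition), C9=C10 (Horner–Wadsworth–Emmons) and C6=C7 (Wittig); rings A and B then form together in one intramolecular Diels–Alder step; the five-membered ring is built last by ring expansion of a cyclobutenol.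
- Enabling feature: ring B carries side by side the quaternary C10, C9 with its one-carbon branch C11 and the oxygenated C8, which is what a C9=C10 enoate (C11 as ester carbon) and a C5=C6–C7=C8–O donor diene leave behind; ring A is only the C1–C4 tether, whose gem-dimethyl carbon C4 sits next to the diene.
- Stereochemistry: C5, C9, C10 (and the temporary C8 ether) come from the E alkenes, the ester-endo transition state and a chiral oxazaborolidinium catalyst; C8 from equatorial methyl addition anti to the axial C10 methyl; the C11 alkene geometry from anti acyl migration and stereoretentive protonolysis; the C–Cl carbon from a catalyst-controlled ketone reduction followed by SN2 chlorination.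

Key step: step 8

Remark on numbering: drimane numbering is used throughout, also for the acyclic precursors (ring A C1–C5 and C10, ring B C5–C10, C11 on C9, β is the face of the C10 methyl); the five-membered ring is C1′ (ylidene carbon), C2′ (ring carbon cis to C9), C3′ (CH), C4′ (isopropoxy carbon, later carbonyl) and C5′ (carbinol, later chloride carbon).
Remark on the target: its 3-hydroxy-enone is a vinylogous acid whose two enol forms interconvert by proton shift, so the hydrolysis product of step 22 is written as the tautomer of the given structure.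

**Step 1**
Reactants: 1 2-(3-chloropropyl)-2-methyl-1,3-dioxolane; 2 diethyl isopropylidenemalonate
Product: 4 diethyl 2-[2-methyl-5-(2-methyl-1,3-dioxolan-2-yl)pentan-2-yl]propanedioate, via Grignard reagent 3 (not isolated)
Conditions: Mg, THF, reflux; then CuI (10 mol %), 2, THF, −20 → 0 °C; aq NH4Cl
Reagents that add atoms: none
Why: Copper-catalysed conjugate addition of a primary Grignard reagent to an alkylidenemalonate is a standard way to a quaternary carbon, here C4 with its two methyl groups, while the dioxolane masks the future C10 ketone.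

**Step 2**
Reactants: 4
Product: 5 ethyl 3,3-dimethyl-6-(2-methyl-1,3-dioxolan-2-yl)hexanoate
Conditions: LiCl, H2O (2 equiv), DMSO, 160 °C
Reagents that add atoms: none
Why: Krapcho dealkoxycarbonylation removes one ester group of the malonate under neutral conditions that should leave the ketal intact.

**Step 3**
Reactants: 5
Product: 7 8-hydroxy-6,6-dimethyloctan-2-one, via ketal alcohol 6 (not isolated)
Conditions: LiAlH4, THF, 0 °C; then 2 M aq HCl, THF, 20 °C
Reagents that add atoms: water, O
Why: Hydride reduction of the ester followed by acid hydrolysis of the dioxolane in the work-up frees the methyl ketone while the other chain end is an alcohol, so that the ketone can be olefinated before any aldehyde is present.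

**Step 4**
Reactants: 7; 8 trimethyl phosphonoacetate
Product: 9 methyl (2E)-9-hydroxy-3,7,7-trimethylnon-2-enoate
Conditions: NaH (1.4 equiv), 8 (1.5 equiv), THF, 0 °C → reflux
Reagents that add atoms: none
Why: Horner–Wadsworth–Emmons olefination of the methyl ketone should give mainly the (2E)-enoate (ester anti to the longer chain), the phosphonate anion being too weak a base to deprotonate the free hydroxyl, and the minor (2Z) isomer is removed by chromatography.

**Step 5**
Reactants: 9
Product: 10 methyl (2E)-3,7,7-trimethyl-9-oxonon-2-enoate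
Conditions: Dess–Martin periodinane (C13H13IO8), CH2Cl2, 20 °C
Reagents that add atoms: none
Why: Dess–Martin oxidation takes the primary alcohol to the aldehyde without touching the enoate.

**Step 6**
Reactants: 10; 11 (triphenylphosphoranylidene)acetaldehyde
Product: 12 methyl (2E,9E)-3,7,7-trimethyl-11-oxoundeca-2,9-dienoate
Conditions: 11 (1.2 equiv), toluene, 80 °C
Reagents that add atoms: none
Why: Wittig reaction of the stabilised formyl ylide with the aliphatic aldehyde should give the (E)-enal (C6=C7), the product enal and the enoate being far less reactive toward the ylide.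

**Step 7**
Reactants: 12
Product: 13 methyl (2E,8E,10E)-3,7,7-trimethyl-11-[(triisopropylsilyl)oxy]undeca-2,8,10-trienoate
Conditions: TIPSOTf (1.1 equiv), Et3N, Et2O, −78 → 0 °C
Reagents that add atoms: triisopropylsilyl trifluoromethanesulfonate, CC(C)[Si](OS(=O)(=O)C(F)(F)F)(C(C)C)C(C)C
Why: Soft enolisation (O-silylation of the enal, loss of a γ-proton from C5) gives the 1-silyloxydiene, E at C7=C8 from the s-trans enal and E at C5=C6 because the quaternary C4 avoids the cis position, while the ester is not enolised by Et3N.

**Step 8**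
Reactants: 13
Product: 14 methyl (5S,8S,9R,10S)-8β-(triisopropylsilyloxy)-12-nordrim-6-en-11-oate [methyl (1R,2S,4aS,8aS)-5,5,8a-trimethyl-2-(triisopropylsilyloxy)-1,2,4a,5,6,7,8,8a-octahydronaphthalene-1-carboxylate]
Conditions: (S)-B-(o-tolyl)-diphenylprolinol oxazaborolidinium triflimide [C24H25BNO][N(SO2CF3)2] (20 mol %, from (S)-α,α-diphenylprolinol, tri-o-tolylboroxine and HNTf2), CH2Cl2, −78 → −20 °C
Reagents that add atoms: none
Why: Proposed new method: the boron Lewis acid binds the ester carbonyl (anti to OMe, with an α-C–H···O contact to the ring oxygen) and the electron-rich 1-silyloxydiene adds to the activated C9=C10 alkene in a concerted, asynchronous [4+2] in which C5–C10 bonding runs ahead of C8–C9, as the polarities demand; the closest known reactions are Lewis-acid-promoted intramolecular Diels–Alder cyclisations of (2E,8E,10E)-undeca-2,8,10-trienoates to trans-octalins and oxazaborolidinium-catalysed intermolecular additions of dienes to acrylate and crotonate esters, but no catalytic enantioselective case with a β,β-disubstituted enoate is known. Ring A closes through the C5–C10 bond with the four-carbon tether C1–C4 folded chair-like, and ring B is the cyclohexene formed by the cycloaddition itself through C5–C10 and C8–C9. The (2E) alkene places the ester cis to the C10 methyl group, the (8E,10E) diene places the silyloxy group and the C4–C5 bond on one face, and the ester-endo transition state makes the ester cis to the silyloxy group and the ring fusion trans (H5 anti to the C10 methyl). The absolute configuration comes from the catalyst, whose phenyl group is expected on the α-C–H···O binding model to cover the Re face of C9 of the bound s-trans enoate so that C8 adds to the Si face, giving 9R and with it 5S, 8S and 10S. The step needs reactivity, endo selectivity and face selectivity: the donor diene, the gem-dimethyl carbon C4 (which favours the folded conformer) and the bulky triisopropylsilyl group (slow silyl transfer to the Lewis acid) are built into the substrate for the first two, and the third rests on the catalyst.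

**Step 9**
Reactants: 14
Product: 15 methyl 8β-(triisopropylsilyloxy)-12-nordriman-11-oate
Conditions: H2 (1 atm), 10% Pd/C, EtOAc, 20 °C
Reagents that add atoms: none
Why: Heterogeneous hydrogenation saturates the only C=C (C6=C7) without forming a stereocentre, and the allylic silyl ether should not be hydrogenolysed in EtOAc.

**Step 10**
Reactants: 15
Product: 16 8β-(triisopropylsilyloxy)-12-nordriman-11-ol
Conditions: LiAlH4, THF, 0 → 20 °C; H2O work-up
Reagents that add atoms: none
Why: LiAlH4 reduction takes the hindered ester to the primary alcohol, and the bulky triisopropylsilyl ether should neither cleave nor migrate to the new alkoxide.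

**Step 11**
Reactants: 16
Product: 17 8β-(triisopropylsilyloxy)-12-nordriman-11-al
Conditions: Dess–Martin periodinane (C13H13IO8), CH2Cl2, 0 → 20 °C
Reagents that add atoms: none
Why: Dess–Martin oxidation gives the aldehyde under non-basic conditions, and the β (equatorial) aldehyde at C9 is also the thermodynamically preferred epimer.

**Step 12**
Reactants: 17
Product: 18 9β-ethynyl-4,4,10β-trimethyl-8β-(triisopropylsilyloxy)-trans-decalin (5αH, 9αH; alkyne carbons C11 and C1′)
Conditions: dimethyl (1-diazo-2-oxopropyl)phosphonate, K2CO3, MeOH, 0 → 20 °C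
Reagents that add atoms: dimethyl (1-diazo-2-oxopropyl)phosphonate, COP(=O)(OC)C(=[N+]=[N-])C(C)=O
Why: Seyferth–Gilbert homologation with the Ohira–Bestmann reagent converts the aldehyde into the terminal alkyne by a one-carbon extension, C9 keeping its equatorial (β) substituent.

**Step 13**
Reactants: 18
Product: 19 9β-ethynyl-4,4,10β-trimethyl-trans-decalin-8β-ol
Conditions: Bu4NF, THF, 50 °C
Reagents that add atoms: none
Why: Fluoride cleaves the secondary silyl ether, and the terminal alkyne is inert to these conditions.

**Step 14**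
Reactants: 19
Product: 20 9β-ethynyl-4,4,10β-trimethyl-trans-decalin-8-one
Conditions: Dess–Martin periodinane (C13H13IO8), CH2Cl2, 0 °C
Reagents that add atoms: none
Why: Dess–Martin oxidation gives the ketone without base, so that the α-ethynyl ketone should not isomerise to the allenyl ketone and C9 keeps its configuration.

**Step 15**
Reactants: 20
Product: 21 9β-ethynyl-4,4,8α,10β-tetramethyl-trans-decalin-8β-ol
Conditions: CeCl3 (dried), MeMgBr, THF, −78 °C; aq NH4Cl
Reagents that add atoms: methylmagnesium bromide, C[Mg]Br
Why: The weakly basic organocerium reagent adds 1,2 to the enolisable ketone, and the methyl group enters along the equatorial trajectory on the α face because the axial approach on the β face is blocked by the axial C10 methyl (as with 3,3,5-trimethylcyclohexanone), which sets 8α-CH3 and 8β-OH.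

**Step 16**
Reactants: 21
Product: 22 9β-ethynyl-4,4,8α,10β-tetramethyl-8β-(trimethylsilyloxy)-trans-decalin
Conditions: TMSOTf, 2,6-lutidine, CH2Cl2, −78 → 0 °C
Reagents that add atoms: trimethylsilyl trifluoromethanesulfonate, C[Si](C)(C)OS(=O)(=O)C(F)(F)F
Why: The silyl triflate silylates the hindered axial tertiary alcohol, which keeps the homopropargylic hydroxyl from adding to the palladium-activated alkyne in step 19 and is removed in the last step.

**Step 17**
Reactants: 23 diisopropyl squarate
Product: 25 3-isopropoxycyclobut-3-ene-1,2-dione, via hydroxycyclobutenone 24 (not isolated)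
Conditions: LiAlH(OtBu)3, THF, −60 → 0 °C; aq HCl work-up; then conc HCl (cat), CH2Cl2, 20 °C
Reagents that add atoms: water, O
Why: The known two-stage route to a semisquarate ester, in which the bulky hydride reduces one carbonyl of the squarate 1,2 and acid then causes allylic transposition with loss of propan-2-ol (the carbinol centre of 24 is lost).

**Step 18**
Reactants: 22; 25
Product: 27 4-hydroxy-3-isopropoxy-4-{[4,4,8α,10β-tetramethyl-8β-(trimethylsilyloxy)-trans-decalin-9β-yl]ethynyl}cyclobut-2-en-1-one (both configurations at the carbinol carbon), via lithium acetylide 26 (not isolated)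
Conditions: n-BuLi (1.05 equiv), THF, −78 °C; then 25, −78 °C; aq NH4Cl
Reagents that add atoms: none
Why: The alkynyllithium adds 1,2 to the more electrophilic carbonyl of the cyclobutenedione (the one that is not a vinylogous ester), and the new carbinol centre, formed unselectively, becomes a carbonyl carbon in the next step.

**Step 19**
Reactants: 27
Product: 28 (E)-4-isopropoxy-2-{[4,4,8α,10β-tetramethyl-8β-(trimethylsilyloxy)-trans-decalin-9β-yl]methylidene}cyclopent-4-ene-1,3-dione (C9 syn to C2′=O, the carbonyl next to the vinylic CH)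
Conditions: Pd(OCOCF3)2 (5 mol %), THF, 20 °C
Reagents that add atoms: none
Why: Palladium-catalysed ring expansion of a 4-alkynyl-4-hydroxycyclobutenone, in which divalent palladium activates the alkyne, the acyl carbon shifts to C1′ anti to palladium with relief of ring strain and the vinyl–palladium bond is protonated with retention, so that C9 ends syn to the migrated carbonyl C2′.

**Step 20**
Reactants: 28
Product: 29 (4S,5Z)-4-hydroxy-3-isopropoxy-5-{[4,4,8α,10β-tetramethyl-8β-(trimethylsilyloxy)-trans-decalin-9β-yl]methylidene}cyclopent-2-en-1-one (carbinol C5′ is S)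
Conditions: (S)-2-methyl-CBS-oxazaborolidine (C18H20BNO, 20 mol %), catecholborane, toluene, −78 °C
Reagents that add atoms: none
Why: Corey–Bakshi–Shibata reduction should take place at the C5′ carbonyl, which is more electrophilic than the vinylogous-ester carbonyl C2′ and lies away from the bulky decalin, and with the alkylidene flank acting as the large group the (S)-catalyst delivers hydride to the Re face to set the (S)-carbinol.

**Step 21**
Reactants: 29
Product: 30 (4R,5E)-4-chloro-3-isopropoxy-5-{[4,4,8α,10β-tetramethyl-8β-(trimethylsilyloxy)-trans-decalin-9β-yl]methylidene}cyclopent-2-en-1-one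
Conditions: PPh3, hexachloroacetone, CH2Cl2, −20 → 0 °C
Reagents that add atoms: hexachloroacetone, O=C(C(Cl)(Cl)Cl)C(Cl)(Cl)Cl
Why: Appel-type chlorination of the allylic alcohol proceeds by SN2 displacement of the oxyphosphonium group with inversion (S to R), since ionisation would give a cyclopentadienyl-type cation and the SN2′ positions are blocked, and the neutral, chloride-poor medium guards against epimerisation.

**Step 22**
Reactants: 30
Product: 32 target, (4E,5R)-5-chloro-3-hydroxy-4-{[8β-hydroxy-4,4,8α,10β-tetramethyl-trans-decalin-9β-yl]methylidene}cyclopent-2-en-1-one, via desilylated chloride 31 (not isolated)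
Conditions: 1 M aq HCl, THF, 0 → 20 °C
Reagents that add atoms: water, O
Why: Dilute acid cleaves the tertiary trimethylsilyl ether and hydrolyses the vinylogous isopropyl ester (addition of water at C4′, loss of propan-2-ol) to the vinylogous acid, under conditions mild enough that the C5′ chloride should keep its configuration.

**Compound list**
1 | 2-(3-chloropropyl)-2-methyl-1,3-dioxolane | CC1(CCCCl)OCCO1 | starting material
2 | diethyl isopropylidenemalonate | CCOC(=O)C(=C(C)C)C(=O)OCC | starting material
3 | [3-(2-methyl-1,3-dioxolan-2-yl)propyl]magnesium chloride | CC1(CCC[Mg]Cl)OCCO1 | intermediate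
4 | diethyl 2-[2-methyl-5-(2-methyl-1,3-dioxolan-2-yl)pentan-2-yl]propanedioate | CCOC(=O)C(C(=O)OCC)C(C)(C)CCCC1(C)OCCO1 | intermediate
5 | ethyl 3,3-dimethyl-6-(2-methyl-1,3-dioxolan-2-yl)hexanoate | CCOC(=O)CC(C)(C)CCCC1(C)OCCO1 | intermediate
6 | 3,3-dimethyl-6-(2-methyl-1,3-dioxolan-2-yl)hexan-1-ol | OCCC(C)(C)CCCC1(C)OCCO1 | intermediate
7 | 8-hydroxy-6,6-dimethyloctan-2-one | CC(=O)CCCC(C)(C)CCO | intermediate
8 | trimethyl phosphonoacetate | COC(=O)CP(=O)(OC)OC | starting material
9 | methyl (2E)-9-hydroxy-3,7,7-trimethylnon-2-enoate | COC(=O)/C=C(\C)CCCC(C)(C)CCO | intermediate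
10 | methyl (2E)-3,7,7-trimethyl-9-oxonon-2-enoate | COC(=O)/C=C(\C)CCCC(C)(C)CC=O | intermediate
11 | (triphenylphosphoranylidene)acetaldehyde | O=CC=P(c1ccccc1)(c1ccccc1)c1ccccc1 | starting material
12 | methyl (2E,9E)-3,7,7-trimethyl-11-oxoundeca-2,9-dienoate | COC(=O)/C=C(\C)CCCC(C)(C)C/C=C/C=O | intermediate
13 | methyl (2E,8E,10E)-3,7,7-trimethyl-11-[(triisopropylsilyl)oxy]undeca-2,8,10-trienoate | COC(=O)/C=C(\C)CCCC(C)(C)/C=C/C=C/O[Si](C(C)C)(C(C)C)C(C)C | intermediate
14 | methyl (5S,8S,9R,10S)-8β-(triisopropylsilyloxy)-12-nordrim-6-en-11-oate | CC1(C)CCC[C@]2(C)[C@@H](C(=O)OC)[C@@H](O[Si](C(C)C)(C(C)C)C(C)C)C=C[C@@H]12 | intermediate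
15 | methyl 8β-(triisopropylsilyloxy)-12-nordriman-11-oate | CC1(C)CCC[C@]2(C)[C@@H](C(=O)OC)[C@@H](O[Si](C(C)C)(C(C)C)C(C)C)CC[C@@H]12 | intermediate
16 | 8β-(triisopropylsilyloxy)-12-nordriman-11-ol | CC1(C)CCC[C@]2(C)[C@@H](CO)[C@@H](O[Si](C(C)C)(C(C)C)C(C)C)CC[C@@H]12 | intermediate
17 | 8β-(triisopropylsilyloxy)-12-nordriman-11-al | CC1(C)CCC[C@]2(C)[C@@H](C=O)[C@@H](O[Si](C(C)C)(C(C)C)C(C)C)CC[C@@H]12 | intermediate
18 | 9β-ethynyl-4,4,10β-trimethyl-8β-(triisopropylsilyloxy)-trans-decalin | CC1(C)CCC[C@]2(C)[C@@H](C#C)[C@@H](O[Si](C(C)C)(C(C)C)C(C)C)CC[C@@H]12 | intermediate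
19 | 9β-ethynyl-4,4,10β-trimethyl-trans-decalin-8β-ol | CC1(C)CCC[C@]2(C)[C@@H](C#C)[C@@H](O)CC[C@@H]12 | intermediate
20 | 9β-ethynyl-4,4,10β-trimethyl-trans-decalin-8-one | CC1(C)CCC[C@]2(C)[C@@H](C#C)C(=O)CC[C@@H]12 | intermediate
21 | 9β-ethynyl-4,4,8α,10β-tetramethyl-trans-decalin-8β-ol | CC1(C)CCC[C@]2(C)[C@@H](C#C)[C@@](C)(O)CC[C@@H]12 | intermediate
22 | 9β-ethynyl-4,4,8α,10β-tetramethyl-8β-(trimethylsilyloxy)-trans-decalin | CC1(C)CCC[C@]2(C)[C@@H](C#C)[C@@](C)(O[Si](C)(C)C)CC[C@@H]12 | intermediate
23 | diisopropyl squarate | CC(C)OC1=C(OC(C)C)C(=O)C1=O | starting material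
24 | 4-hydroxy-2,3-diisopropoxycyclobut-2-en-1-one (racemic) | CC(C)OC1=C(OC(C)C)C(O)C1=O | intermediate
25 | 3-isopropoxycyclobut-3-ene-1,2-dione | CC(C)OC1=CC(=O)C1=O | intermediate
26 | lithium acetylide of 22 | CC1(C)CCC[C@]2(C)[C@@H](C#C[Li])[C@@](C)(O[Si](C)(C)C)CC[C@@H]12 | intermediate
27 | 4-hydroxy-3-isopropoxy-4-{[4,4,8α,10β-tetramethyl-8β-(trimethylsilyloxy)-trans-decalin-9β-yl]ethynyl}cyclobut-2-en-1-one (carbinol epimers) | CC1(C)CCC[C@]2(C)[C@@H](C#CC3(O)C(OC(C)C)=CC3=O)[C@@](C)(O[Si](C)(C)C)CC[C@@H]12 | intermediate
28 | (E)-4-isopropoxy-2-{[4,4,8α,10β-tetramethyl-8β-(trimethylsilyloxy)-trans-decalin-9β-yl]methylidene}cyclopent-4-ene-1,3-dione | CC1(C)CCC[C@]2(C)[C@@H](/C=C3\C(=O)C=C(OC(C)C)C3=O)[C@@](C)(O[Si](C)(C)C)CC[C@@H]12 | intermediate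
29 | (4S,5Z)-4-hydroxy-3-isopropoxy-5-{[4,4,8α,10β-tetramethyl-8β-(trimethylsilyloxy)-trans-decalin-9β-yl]methylidene}cyclopent-2-en-1-one | CC1(C)CCC[C@]2(C)[C@@H](/C=C3\C(=O)C=C(OC(C)C)[C@H]3O)[C@@](C)(O[Si](C)(C)C)CC[C@@H]12 | intermediate
30 | (4R,5E)-4-chloro-3-isopropoxy-5-{[4,4,8α,10β-tetramethyl-8β-(trimethylsilyloxy)-trans-decalin-9β-yl]methylidene}cyclopent-2-en-1-one | CC1(C)CCC[C@]2(C)[C@@H](/C=C3\C(=O)C=C(OC(C)C)[C@@H]3Cl)[C@@](C)(O[Si](C)(C)C)CC[C@@H]12 | intermediate
31 | (4R,5E)-4-chloro-5-{[8β-hydroxy-4,4,8α,10β-tetramethyl-trans-decalin-9β-yl]methylidene}-3-isopropoxycyclopent-2-en-1-one | CC1(C)CCC[C@]2(C)[C@@H](/C=C3\C(=O)C=C(OC(C)C)[C@@H]3Cl)[C@@](C)(O)CC[C@@H]12 | intermediate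
32 | (4E,5R)-5-chloro-3-hydroxy-4-{[8β-hydroxy-4,4,8α,10β-tetramethyl-trans-decalin-9β-yl]methylidene}cyclopent-2-en-1-one (CNP0279879.2) | CC1(C)CCC[C@]2(C)[C@@H](/C=C3\C(O)=CC(=O)[C@@H]3Cl)[C@@](C)(O)CC[C@@H]12 | target

**Step count**
Total: 22 steps. Longest linear sequence: 21 steps (steps 1–16 and 18–22); step 17 is a one-step side branch.

**Steps most likely to fail**

Step 8. The cationic boron catalyst may fail to turn over with the hindered β,β-disubstituted ester. The cyclisation may also go stepwise (Mukaiyama–Michael addition, then ring closure) with silyl transfer to the Lewis acid, which would erode enantio- and endo-selectivity. The facial sense may be opposite to the binding model, in which case the catalyst from (R)-diphenylprolinol would be used. The fallback moves activation and face control to a covalently bound auxiliary, a known type of asymmetric intramolecular Diels–Alder reaction of trienimides; it sets out from 7 and comes back to the route at 16. Horner–Wadsworth–Emmons olefination of 7 with diethyl {2-[(4S)-4-benzyl-2-oxo-1,3-oxazolidin-3-yl]-2-oxoethyl}phosphonate (NaH, THF) would give the hydroxy enimide F1. Dess–Martin oxidation would give the aldehyde F2, Wittig reaction with 11 the enal F3, and TIPSOTf/Et3N the silyloxy trienimide F4. Me2AlCl (1.4 equiv, CH2Cl2, −30 °C) forms the cationic chelate of the s-cis enimide, in which the benzyl group covers the Re face of C9, and endo cyclisation should give the imide adduct F5. Hydrogenation (H2, Pd/C, EtOAc) would give the saturated imide F6, and LiBH4 (Et2O, H2O, 0 °C) removes the auxiliary to give 16.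

Step 20. The reduction may take the conjugate path at C11, may occur at the C2′ carbonyl, or may show low or reversed facial selectivity because both groups flanking the C5′ carbonyl are sp2 carbons. The fallback gives up reagent control of the face; it sets out from 28 and comes back at 29. Luche reduction of 28 (NaBH4, CeCl3·7H2O, MeOH, −78 °C) is selective for 1,2-reduction of the more electrophilic carbonyl but not for a face, and should give 29 together with its (4R)-carbinol epimer F7. The two are diastereomers and are separated by chromatography, and F7 is oxidised back to 28 with MnO2 (CH2Cl2, 20 °C) and recycled.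

Step 12. Under K2CO3 in methanol the aldehyde may lose the β-silyloxy group by E1cB elimination through the C9 enolate (axial leaving group), or the hindered carbonyl may react too slowly to compete with this. The fallback avoids base at the aldehyde stage by Corey–Fuchs homologation; it sets out from 17 and comes back at 18. CBr4 and PPh3 (CH2Cl2, 0 °C) would give the dibromoalkene F8, and n-BuLi (2.2 equiv, THF, −78 °C, then aq NH4Cl) converts it into 18 by lithium–bromine exchange and 1,2-shift.

**Further compounds**
F1 | step 8 | (4S)-4-benzyl-3-[(2E)-9-hydroxy-3,7,7-trimethylnon-2-enoyl]-1,3-oxazolidin-2-one | OCCC(C)(C)CCC/C(C)=C/C(=O)N1[C@@H](Cc2ccccc2)COC1=O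
F2 | step 8 | (4S)-4-benzyl-3-[(2E)-3,7,7-trimethyl-9-oxonon-2-enoyl]-1,3-oxazolidin-2-one | O=CCC(C)(C)CCC/C(C)=C/C(=O)N1[C@@H](Cc2ccccc2)COC1=O
F3 | step 8 | (4S)-4-benzyl-3-[(2E,9E)-3,7,7-trimethyl-11-oxoundeca-2,9-dienoyl]-1,3-oxazolidin-2-one | O=C/C=C/CC(C)(C)CCC/C(C)=C/C(=O)N1[C@@H](Cc2ccccc2)COC1=O
F4 | step 8 | (4S)-4-benzyl-3-{(2E,8E,10E)-3,7,7-trimethyl-11-[(triisopropylsilyl)oxy]undeca-2,8,10-trienoyl}-1,3-oxazolidin-2-one | CC(C)[Si](O/C=C/C=C/C(C)(C)CCC/C(C)=C/C(=O)N1[C@@H](Cc2ccccc2)COC1=O)(C(C)C)C(C)C
F5 | step 8 | (4S)-4-benzyl-3-[8β-(triisopropylsilyloxy)-12-nordrim-6-en-11-oyl]-1,3-oxazolidin-2-one | CC1(C)CCC[C@]2(C)[C@@H](C(=O)N3[C@@H](Cc4ccccc4)COC3=O)[C@@H](O[Si](C(C)C)(C(C)C)C(C)C)C=C[C@@H]12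
F6 | step 8 | (4S)-4-benzyl-3-[8β-(triisopropylsilyloxy)-12-nordriman-11-oyl]-1,3-oxazolidin-2-one | CC1(C)CCC[C@]2(C)[C@@H](C(=O)N3[C@@H](Cc4ccccc4)COC3=O)[C@@H](O[Si](C(C)C)(C(C)C)C(C)C)CC[C@@H]12
F7 | step 20 | (4R,5Z)-4-hydroxy-3-isopropoxy-5-{[4,4,8α,10β-tetramethyl-8β-(trimethylsilyloxy)-trans-decalin-9β-yl]methylidene}cyclopent-2-en-1-one | CC1(C)CCC[C@]2(C)[C@@H](/C=C3\C(=O)C=C(OC(C)C)[C@@H]3O)[C@@](C)(O[Si](C)(C)C)CC[C@@H]12
F8 | step 12 | 9β-(2,2-dibromoethenyl)-4,4,10β-trimethyl-8β-(triisopropylsilyloxy)-trans-decalin | CC1(C)CCC[C@]2(C)[C@@H](C=C(Br)Br)[C@@H](O[Si](C(C)C)(C(C)C)C(C)C)CC[C@@H]12
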